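## Structural features

The target (C30H20O10) is a biflavonoid ether. A (2S)-5,7-dihydroxyflavanone unit (rings A, C and B) is joined through the oxygen on C4' of its para-phenylene ring B to C3 of a 5,7,4'-trihydroxyflavone unit (rings A', C' and B'). The flavonol 3-oxygen is therefore an aryl enol ether, flanked by the C2 aryl group and the C4 carbonyl of ring C'. The only stereocentre is C2 of the flavanone (S), with no neighbouring stereocentre. It is benzylic, carries the ring oxygen O1 and lies β to the C4 ketone, so base or a strong Lewis acid can erase it by reversible opening of ring C to the 2'-hydroxychalcone. The fragile groups are the five free phenols (the two C5 hydroxyls are hydrogen-bonded to the carbonyls), the nucleophile-sensitive C2 of chromone ring C', and the hindered, weakly nucleophilic flavonol 3-oxygen. The real difficulty is twofold: making the hindered C3–O–aryl ether, and delivering the flavanone as one enantiomer while the phenols are unveiled last without reopening ring C. The key step exploits ring A of the flavanone: O1 sits on C8a and the acyl carbon C4 on the adjacent C4a, with the C5 oxygen on the other side of C4a and the C7 oxygen para to it. That is the pattern formed when a carboxylate adds across a 3,5-dialkoxybenzyne, oxygen to the distal and acyl to the proximal aryne carbon.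

## Logic of the disconnections

25 to 24. The five O–CH2Ph bonds are cut. All phenols, those of flavanone ring A included, are carried as one kind of ether, so a single neutral hydrogenolysis ends the route. A mixed ether scheme would need a strong Lewis acid at the last step, next to the ionisable C2 centre. The forward step must spare the benzylic C2–O1 bond and the two C4 ketones.

24 to 23. The O1–C2 bond of ring C is cut (retro-oxa-Michael). This removes the only stereocentre and leaves an achiral, planar precursor. The forward 6-endo closure must be enantioselective under catalyst control, and 23 must not close by itself before the catalyst acts.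

23 to 13 and 20 (through 21). Two bonds to ring A are cut: the aryl C–O bond of the 2'-hydroxyl (later O1–C8a) and the aryl–acyl bond (later C4–C4a). Both lie on adjacent carbons, so one aryne insertion makes them together and brings in ring A as an intact benzene ring. 23 falls into two fragments, with the whole flavonol ether held in 13. The forward step needs regiocontrol of aryne capture, acyl transfer faster than protonation of the aryl anion, and tolerance of chromone and benzyl ethers to hot fluoride.

13 to 10 and 11. The Cα=Cβ bond of the acrylic acid is cut. The acid is traced to an aldehyde and a two-carbon donor. The forward condensation must decarboxylate to the E acid.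

10 to 8 and 9. The aryl C–O bond between the benzaldehyde ring and the flavonol oxygen is cut. This separates a simple activated aryl fluoride from the flavonol. The hindered enolic oxygen of 8 must displace fluoride activated only by a para formyl group, with oxygen excluded.

8 to 6 (through 7), 6 to 4 (through 5), 4 to 2 and 3, 2 to 1. The C3–O bond is cut first, so the 3-hydroxyl comes from oxidation of a flavone; a direct oxidative cyclisation of 4 to 8 is unreliable when C6' is substituted. Then the O1–C2 bond and the C2=C3 unsaturation are removed, the Cα=Cβ bond of 4 is cut in an aldol sense, and two benzyl–oxygen bonds are cut. The forward benzylation must leave the chelated hydroxyl of 1 free.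

20 to 18 (through 19), 18 to 15 (through 16 and 17), 15 to 14. The S–O bond of the triflate and the C2–Si bond are cut. The carbamate group serves first as the ortho-directing group and then leaves under mild amine conditions. Lithiation ortho to the carbamate must be faster than deprotonation of the benzylic ether positions.

## Other disconnections considered

Alternative 1: The cut is through ring C' of the flavonol, at C3–C4 and O1–C8a.
- **Forward step:** the lithium enolate of 1-[4-(benzyloxy)phenyl]-2-(4-bromophenoxy)ethan-1-one A1 would be C-acylated by 2,4,6-trifluorobenzoyl chloride A2. The diketone enolate oxygen would then displace an ortho fluoride to give 2-(4-benzyloxyphenyl)-3-(4-bromophenoxy)-5,7-difluoro-4H-chromen-4-one A3.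
- **In favour:** the C3–O–aryl ether is already in A1, where it comes from a simple phenoxide alkylation. No C3 oxidation and no arylation of a hindered flavonolate is needed. The ring-closing SNAr is intramolecular and activated by the ortho carbonyl.
- **Against:** the C5 and C7 oxygens arrive as fluorides. They would have to be exchanged for benzyloxy groups in two further SNAr reactions on a chromone whose C2 is also open to alkoxide. The bromide would still need a Heck coupling to reach 13. The enolate acylation consumes a second equivalent of base and can go to oxygen.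
- **Comparison:** on structure, A3 addresses only the flavonol half; it would replace steps 1 to 6 and feed 13 into the aryne step. On mechanism, its intramolecular fluoride displacement is more dependable than the intermolecular one of step 5, and on that point it is the better. On step economy it is about equal, perhaps one step shorter to 13. Its late double fluoride exchange on a base-sensitive chromone is a risk the chosen plan does not carry.

Alternative 2: The cut is the C4a–C5 bond of flavanone ring A, opening the ring to a polyketide chain.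
- **Forward step:** Mg(OMe)2 would promote a Claisen cyclisation of methyl (9R)-9-[(tert-butyldimethylsilyl)oxy]-9-(4-{[5,7-bis(benzyloxy)-2-(4-benzyloxyphenyl)-4-oxo-4H-chromen-3-yl]oxy}phenyl)-3,5,7-trioxononanoate A4. The C6 methylene would attack the ester carbon to give the 2,4,6-trihydroxyphenyl ketone A5. Desilylation and an invertive Mitsunobu etherification would then close ring C to the 2S centre.
- **In favour:** the plan is biomimetic and needs no aryne precursor. The stereocentre would be set in an open chain by dependable asymmetric reduction or aldol chemistry and transferred by SN2 inversion. That is potentially more reliable enantiocontrol than step 11, and on that point it is the better.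
- **Against:** A4 must be built by stepwise polyanion chain extension on the most advanced fragment. The β-silyloxy ketone can eliminate to the enone under the basic magnesium alkoxide, which would destroy the stereocentre. An aldol mode of cyclisation to a resorcylate competes with the Claisen mode. A5 would enter the Mitsunobu step with three free phenols.
- **Comparison:** on structure, six carbons must be assembled and aromatised to make a ring that the chosen plan introduces intact as 21. On mechanism, the regiochemistry of cyclisation is less secure than aryne capture directed by an alkoxy group. On step economy it is clearly longer and more linear.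

Alternative 3: The cut is through ring C' of the flavonol, at C2–C3 and O1–C2.
- **Forward step:** 1-[2,4-bis(benzyloxy)-6-hydroxyphenyl]-2-[4-(1,3-dioxolan-2-yl)phenoxy]ethan-1-one A6 would be O-aroylated with 4-(benzyloxy)benzoyl chloride A7. A base-induced O-to-C aroyl shift of the Baker–Venkataraman type and cyclodehydration would give 5,7-bis(benzyloxy)-2-(4-benzyloxyphenyl)-3-[4-(1,3-dioxolan-2-yl)phenoxy]-4H-chromen-4-one A8. Acetal hydrolysis would lead to 10.
- **In favour:** this is classical ionic carbonyl chemistry. It needs no C3 oxidation, no dioxirane and no SNAr on a flavonolate, and on these points it is the better. If 10 were then condensed with 2 under Claisen–Schmidt conditions, 23 would result without steps 6 to 10. That is shorter than the chosen plan and is named as better on step economy; it is kept as the fallback for step 10.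
- **Against:** A6 is not trivial to reach. α-Halogenation of 2 competes with halogenation of the electron-rich ring, and an α-halo ketone with a free ortho hydroxyl tends to close to a benzofuranone under base. A6 would need a Hoesch-type acylation or extra protection. The acetal adds a protection and a release.
- **Comparison:** on structure it reaches the same intermediate 10 in a similar number of steps, so it is equal there. On mechanism it avoids an intermediate as short-lived as 21 and is more predictable. The chosen plan instead attaches flavanone ring A last, both bonds in one operation, and exposes the advanced aldehyde to no aldol equilibrium.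

Key step: step 10

Assumption: 3,5-bis(benzyloxy)phenol, 4-(benzyloxy)benzaldehyde and 4-fluorobenzaldehyde are taken as catalogue compounds.
Assumption: the quinidine-derived thiourea of step 11 is taken to give the 2S antipode; the quinine-derived pseudo-enantiomer would be used if the sense of induction proved opposite.
Remark: the regiochemistry of 20 and 21 was checked against ring A of 25 and needs no correction; the one design change is benzyl in place of isopropyl ethers on the aryne precursor, so that a single hydrogenolysis ends the route.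

## Route

Step 1
Reactants: 1 2,4,6-trihydroxyacetophenone
Product: 2 1-[2,4-bis(benzyloxy)-6-hydroxyphenyl]ethan-1-one
Conditions: BnBr (2.1 equiv), K2CO3, DMF, 0 °C to rt
Reagents that add atoms: benzyl bromide, BrCc1ccccc1
Why: Williamson ether synthesis; the hydroxyl hydrogen-bonded to the acetyl carbonyl is the least reactive and should stay free when the halide is limited to two equivalents.

Step 2
Reactants: 2 1-[2,4-bis(benzyloxy)-6-hydroxyphenyl]ethan-1-one; 3 4-(benzyloxy)benzaldehyde
Product: 4 (E)-1-[2,4-bis(benzyloxy)-6-hydroxyphenyl]-3-[4-(benzyloxy)phenyl]prop-2-en-1-one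
Conditions: KOH, EtOH/THF, rt; then aq. HCl
Reagents that add atoms: none
Why: Claisen–Schmidt condensation; the aldol adduct eliminates by E1cB to the E enone, and the chalcone phenoxide is the stable form in strong base, so no ring closure is expected.

Step 3
Reactants: 4 (E)-1-[2,4-bis(benzyloxy)-6-hydroxyphenyl]-3-[4-(benzyloxy)phenyl]prop-2-en-1-one
Product: 6 5,7-bis(benzyloxy)-2-[4-(benzyloxy)phenyl]-4H-chromen-4-one, via racemic flavanone 5 (not isolated)
Conditions: I2 (10 mol %), DMSO, 130 °C, short reaction time
Reagents that add atoms: none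
Why: Iodine-mediated oxidative cyclisation of a 2'-hydroxychalcone: oxa-Michael closure to 5, α-iodination and loss of HI give the flavone, and DMSO reoxidises HI so that iodine stays catalytic; a short reaction time limits HI cleavage of the C5 benzyl ether.

Step 4
Reactants: 6 5,7-bis(benzyloxy)-2-[4-(benzyloxy)phenyl]-4H-chromen-4-one
Product: 8 5,7-bis(benzyloxy)-2-[4-(benzyloxy)phenyl]-3-hydroxy-4H-chromen-4-one, via flavone epoxide 7 (not isolated)
Conditions: DMDO, acetone/CH2Cl2, 0 °C to rt; then p-TsOH (cat.), CH2Cl2, rt
Reagents that add atoms: dimethyldioxirane, CC1(C)OO1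
Why: Dioxirane epoxidation of the C2=C3 bond, then acid-catalysed opening at C2 (cation stabilised by O1 and the aryl group) and loss of H3 give the 3-hydroxyflavone; this avoids the Algar–Flynn–Oyamada reaction, which tends to give aurones when C6' of the chalcone is substituted.

Step 5
Reactants: 8 5,7-bis(benzyloxy)-2-[4-(benzyloxy)phenyl]-3-hydroxy-4H-chromen-4-one; 9 4-fluorobenzaldehyde
Product: 10 4-{[5,7-bis(benzyloxy)-2-(4-benzyloxyphenyl)-4-oxo-4H-chromen-3-yl]oxy}benzaldehyde
Conditions: Cs2CO3, DMF, 110 °C, Ar
Reagents that add atoms: none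
Why: SNAr diaryl ether synthesis; the caesium flavonolate adds to C4 of the aldehyde to give a Meisenheimer intermediate stabilised by the para formyl group, and fluoride leaves; argon prevents base-induced oxygenolysis of the flavonolate.

Step 6
Reactants: 10 4-{[5,7-bis(benzyloxy)-2-(4-benzyloxyphenyl)-4-oxo-4H-chromen-3-yl]oxy}benzaldehyde; 11 malonic acid
Product: 13 (E)-3-(4-{[5,7-bis(benzyloxy)-2-(4-benzyloxyphenyl)-4-oxo-4H-chromen-3-yl]oxy}phenyl)acrylic acid, via arylidenemalonic acid 12 (not isolated)
Conditions: pyridine, piperidine (cat.), 95 °C; then aq. HCl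
Reagents that add atoms: none
Why: Knoevenagel–Doebner condensation; 12 loses CO2 in hot pyridine to give the E-cinnamic acid.

Step 7
Reactants: 14 3,5-bis(benzyloxy)phenol
Product: 15 3,5-bis(benzyloxy)phenyl N-isopropylcarbamate
Conditions: i-PrNCO, Et3N (cat.), CH2Cl2, rt
Reagents that add atoms: isopropyl isocyanate, CC(C)N=C=O
Why: Base-catalysed addition of the phenol to the isocyanate; the carbamate is the directing group for step 8 and a leaving group removable by amines in step 9.

Step 8
Reactants: 15 3,5-bis(benzyloxy)phenyl N-isopropylcarbamate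
Product: 18 3,5-bis(benzyloxy)-2-(trimethylsilyl)phenyl N-isopropylcarbamate, via N-silyl carbamate 16 (not isolated), via N-silyl C-silyl carbamate 17 (not isolated)
Conditions: TBSOTf, TMEDA, Et2O, 0 °C to rt; then n-BuLi, TMEDA, −78 °C; TMSCl, −78 °C to rt; aq. NaHSO4
Reagents that add atoms: chlorotrimethylsilane, C[Si](C)(C)Cl
Why: Directed ortho-metalation: in situ N-silylation masks the N–H, the carbamate directs n-BuLi to C2 (the site it shares with the C3 benzyloxy group), and TMSCl traps the aryllithium; at −78 °C this should outpace benzylic deprotonation and anionic Fries migration, and the N–Si bond is cleaved on acidic work-up.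

Step 9
Reactants: 18 3,5-bis(benzyloxy)-2-(trimethylsilyl)phenyl N-isopropylcarbamate
Product: 20 3,5-bis(benzyloxy)-2-(trimethylsilyl)phenyl trifluoromethanesulfonate, via silylphenol 19 (not isolated)
Conditions: DBU, Et2NH, MeCN, 40 °C; then PhNTf2, rt
Reagents that add atoms: N-phenylbis(trifluoromethanesulfonimide), O=S(=O)(N(c1ccccc1)S(=O)(=O)C(F)(F)F)C(F)(F)F
Why: DBU induces E1cB loss of isopropyl isocyanate, diethylamine traps it as the urea, and the phenoxide of 19 is triflated in the same pot; the aryl–silicon bond should survive these mild aprotic conditions.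

Step 10
Reactants: 13 (E)-3-(4-{[5,7-bis(benzyloxy)-2-(4-benzyloxyphenyl)-4-oxo-4H-chromen-3-yl]oxy}phenyl)acrylic acid; 20 3,5-bis(benzyloxy)-2-(trimethylsilyl)phenyl trifluoromethanesulfonate
Product: 23 (E)-1-[2,4-bis(benzyloxy)-6-hydroxyphenyl]-3-(4-{[5,7-bis(benzyloxy)-2-(4-benzyloxyphenyl)-4-oxo-4H-chromen-3-yl]oxy}phenyl)prop-2-en-1-one, via aryne 21 (not isolated), via racemic flavanone 22 (not isolated)
Conditions: CsF (4 equiv), 20 (1.5 equiv), THF, 125 °C, sealed tube; then KOH, EtOH/THF/H2O, rt; AcOH
Reagents that add atoms: none
Why: Fluoride attacks silicon of 20 and triflate leaves, giving aryne 21; the caesium carboxylate of 13 adds through oxygen to the aryne carbon remote from the C3 benzyloxy group, which places the aryl anion on the carbon next to that inductively withdrawing oxygen. The anion attacks the neighbouring ester carbonyl and the strained four-membered alkoxide collapses with C–O cleavage to the ortho-acylphenoxide, so the aryl C–O bond (later O1–C8a) and the aryl–acyl bond (later C4–C4a) form in one operation. The closest known reaction type is the fluoride-induced insertion of arynes into the C–O bond of carboxylic acids, which is documented for α,β-unsaturated acids and gives ortho-hydroxyaryl enones and 4-chromanones. No ring is retained and no stereocentre is created: the part of the phenoxide that closes ring C by 6-endo-trig oxa-Michael addition to racemic 22 is reopened by hydroxide through E1cB elimination, because the chalcone phenoxide is the resting state in strong base, and acidification releases 23. The selectivity needed is regiochemical and is secured by the benzyloxy group beside the triple bond, which distorts and polarises the aryne so that the nucleophile goes to the distal carbon; the second benzyloxy group, para to the anion, does not oppose this. Acyl transfer must outrun protonation of the aryl anion, which the high temperature and the single carboxyl proton as the only proton source favour; any aryl ester from simple O-arylation would be saponified in the hydroxide treatment and 13 recovered. The E alkene of 13 is not involved and is retained in 23.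

Step 11
Reactants: 23 (E)-1-[2,4-bis(benzyloxy)-6-hydroxyphenyl]-3-(4-{[5,7-bis(benzyloxy)-2-(4-benzyloxyphenyl)-4-oxo-4H-chromen-3-yl]oxy}phenyl)prop-2-en-1-one
Product: 24 (2S)-5,7-bis(benzyloxy)-2-(4-{[5,7-bis(benzyloxy)-2-(4-benzyloxyphenyl)-4-oxo-4H-chromen-3-yl]oxy}phenyl)chroman-4-one
Conditions: 9-amino-9-deoxy-epi-quinidine 3,5-bis(trifluoromethyl)phenyl thiourea (20 mol %), toluene, 0 °C to rt
Reagents that add atoms: none
Why: Organocatalytic enantioselective intramolecular oxa-Michael addition of a 2'-hydroxychalcone: the quinuclidine nitrogen activates the phenol, the thiourea binds the enone carbonyl, and 6-endo-trig attack of oxygen on Cβ on the face left open in this chiral assembly sets C2. The C6' benzyloxy group twists the enone and makes closure favourable, and crystallisation can raise the enantiomeric purity.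

Step 12
Reactants: 24 (2S)-5,7-bis(benzyloxy)-2-(4-{[5,7-bis(benzyloxy)-2-(4-benzyloxyphenyl)-4-oxo-4H-chromen-3-yl]oxy}phenyl)chroman-4-one
Product: 25 (2S)-5,7-dihydroxy-2-(4-{[5,7-dihydroxy-2-(4-hydroxyphenyl)-4-oxo-4H-chromen-3-yl]oxy}phenyl)chroman-4-one (CNP0144321.1)
Conditions: H2 (1 atm), 10% Pd/C, EtOAc/MeOH, rt
Reagents that add atoms: none
Why: Hydrogenolysis of the five benzyl aryl ethers under neutral conditions; with no base or Lewis acid present the C2 centre should not be touched, and the tetrasubstituted C2=C3 bond of the flavonol, the hydrogen-bonded C4 ketones and the diaryl ether should survive if the reaction is stopped at full conversion.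

## Compound list

1 | 2,4,6-trihydroxyacetophenone | CC(=O)c1c(O)cc(O)cc1O | starting material
2 | 1-[2,4-bis(benzyloxy)-6-hydroxyphenyl]ethan-1-one | CC(=O)c1c(O)cc(OCc2ccccc2)cc1OCc1ccccc1 | intermediate
3 | 4-(benzyloxy)benzaldehyde | O=Cc1ccc(OCc2ccccc2)cc1 | starting material
4 | (E)-1-[2,4-bis(benzyloxy)-6-hydroxyphenyl]-3-[4-(benzyloxy)phenyl]prop-2-en-1-one | O=C(/C=C/c1ccc(OCc2ccccc2)cc1)c1c(O)cc(OCc2ccccc2)cc1OCc1ccccc1 | intermediate
5 | racemic 5,7-bis(benzyloxy)-2-[4-(benzyloxy)phenyl]chroman-4-one | O=C1CC(c2ccc(OCc3ccccc3)cc2)Oc2cc(OCc3ccccc3)cc(OCc3ccccc3)c21 | intermediate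
6 | 5,7-bis(benzyloxy)-2-[4-(benzyloxy)phenyl]-4H-chromen-4-one | O=c1cc(-c2ccc(OCc3ccccc3)cc2)oc2cc(OCc3ccccc3)cc(OCc3ccccc3)c12 | intermediate
7 | racemic 5,7-bis(benzyloxy)-2-[4-(benzyloxy)phenyl]-2,3-epoxychroman-4-one | O=C1C2OC2(c2ccc(OCc3ccccc3)cc2)Oc2cc(OCc3ccccc3)cc(OCc3ccccc3)c21 | intermediate
8 | 5,7-bis(benzyloxy)-2-[4-(benzyloxy)phenyl]-3-hydroxy-4H-chromen-4-one | O=c1c(O)c(-c2ccc(OCc3ccccc3)cc2)oc2cc(OCc3ccccc3)cc(OCc3ccccc3)c12 | intermediate
9 | 4-fluorobenzaldehyde | O=Cc1ccc(F)cc1 | starting material
10 | 4-{[5,7-bis(benzyloxy)-2-(4-benzyloxyphenyl)-4-oxo-4H-chromen-3-yl]oxy}benzaldehyde | O=Cc1ccc(Oc2c(-c3ccc(OCc4ccccc4)cc3)oc3cc(OCc4ccccc4)cc(OCc4ccccc4)c3c2=O)cc1 | intermediate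
11 | malonic acid | OC(=O)CC(=O)O | starting material
12 | 2-(4-{[5,7-bis(benzyloxy)-2-(4-benzyloxyphenyl)-4-oxo-4H-chromen-3-yl]oxy}benzylidene)malonic acid | OC(=O)C(=Cc1ccc(Oc2c(-c3ccc(OCc4ccccc4)cc3)oc3cc(OCc4ccccc4)cc(OCc4ccccc4)c3c2=O)cc1)C(=O)O | intermediate
13 | (E)-3-(4-{[5,7-bis(benzyloxy)-2-(4-benzyloxyphenyl)-4-oxo-4H-chromen-3-yl]oxy}phenyl)acrylic acid | OC(=O)/C=C/c1ccc(Oc2c(-c3ccc(OCc4ccccc4)cc3)oc3cc(OCc4ccccc4)cc(OCc4ccccc4)c3c2=O)cc1 | intermediate
14 | 3,5-bis(benzyloxy)phenol | Oc1cc(OCc2ccccc2)cc(OCc2ccccc2)c1 | starting material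
15 | 3,5-bis(benzyloxy)phenyl N-isopropylcarbamate | CC(C)NC(=O)Oc1cc(OCc2ccccc2)cc(OCc2ccccc2)c1 | intermediate
16 | 3,5-bis(benzyloxy)phenyl N-(tert-butyldimethylsilyl)-N-isopropylcarbamate | CC(C)N(C(=O)Oc1cc(OCc2ccccc2)cc(OCc2ccccc2)c1)[Si](C)(C)C(C)(C)C | intermediate
17 | 3,5-bis(benzyloxy)-2-(trimethylsilyl)phenyl N-(tert-butyldimethylsilyl)-N-isopropylcarbamate | CC(C)N(C(=O)Oc1cc(OCc2ccccc2)cc(OCc2ccccc2)c1[Si](C)(C)C)[Si](C)(C)C(C)(C)C | intermediate
18 | 3,5-bis(benzyloxy)-2-(trimethylsilyl)phenyl N-isopropylcarbamate | CC(C)NC(=O)Oc1cc(OCc2ccccc2)cc(OCc2ccccc2)c1[Si](C)(C)C | intermediate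
19 | 3,5-bis(benzyloxy)-2-(trimethylsilyl)phenol | Oc1cc(OCc2ccccc2)cc(OCc2ccccc2)c1[Si](C)(C)C | intermediate
20 | 3,5-bis(benzyloxy)-2-(trimethylsilyl)phenyl trifluoromethanesulfonate | C[Si](C)(C)c1c(OCc2ccccc2)cc(OCc2ccccc2)cc1OS(=O)(=O)C(F)(F)F | intermediate
21 | 3,5-bis(benzyloxy)benzyne (1,2-didehydro-3,5-bis(benzyloxy)benzene) | C1#CC(OCc2ccccc2)=CC(OCc2ccccc2)=C1 | intermediate
22 | racemic 5,7-bis(benzyloxy)-2-(4-{[5,7-bis(benzyloxy)-2-(4-benzyloxyphenyl)-4-oxo-4H-chromen-3-yl]oxy}phenyl)chroman-4-one | O=C1CC(c2ccc(Oc3c(-c4ccc(OCc5ccccc5)cc4)oc4cc(OCc5ccccc5)cc(OCc5ccccc5)c4c3=O)cc2)Oc2cc(OCc3ccccc3)cc(OCc3ccccc3)c21 | intermediate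
23 | (E)-1-[2,4-bis(benzyloxy)-6-hydroxyphenyl]-3-(4-{[5,7-bis(benzyloxy)-2-(4-benzyloxyphenyl)-4-oxo-4H-chromen-3-yl]oxy}phenyl)prop-2-en-1-one | O=C(/C=C/c1ccc(Oc2c(-c3ccc(OCc4ccccc4)cc3)oc3cc(OCc4ccccc4)cc(OCc4ccccc4)c3c2=O)cc1)c1c(O)cc(OCc2ccccc2)cc1OCc1ccccc1 | intermediate
24 | (2S)-5,7-bis(benzyloxy)-2-(4-{[5,7-bis(benzyloxy)-2-(4-benzyloxyphenyl)-4-oxo-4H-chromen-3-yl]oxy}phenyl)chroman-4-one | O=C1C[C@@H](c2ccc(Oc3c(-c4ccc(OCc5ccccc5)cc4)oc4cc(OCc5ccccc5)cc(OCc5ccccc5)c4c3=O)cc2)Oc2cc(OCc3ccccc3)cc(OCc3ccccc3)c21 | intermediate
25 | (2S)-5,7-dihydroxy-2-(4-{[5,7-dihydroxy-2-(4-hydroxyphenyl)-4-oxo-4H-chromen-3-yl]oxy}phenyl)chroman-4-one | O=C1C[C@@H](c2ccc(Oc3c(-c4ccc(O)cc4)oc4cc(O)cc(O)c4c3=O)cc2)Oc2cc(O)cc(O)c21 | target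

## Step count and risk

Total step count: 12. Longest linear sequence: 9 steps (steps 1 to 6, then 10, 11 and 12); the aryne branch is steps 7 to 9.

Least certain steps:

- **Step 10 (key step).** The aryl anion may be protonated before it transfers the acyl group, which stops the sequence at simple O-arylation. The product phenoxide may capture a second aryne. Hydroxide used for ring reopening may also attack C2 of the chromone. Fallback: starting from 10 and 2, a Claisen–Schmidt condensation (KOH, EtOH/THF, rt, then acid) would give 23 directly and rejoin the route at 23. This fallback makes no compound outside the list (F0).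

- **Step 11.** Facial selectivity may be poor, an uncatalysed racemic closure may compete, or the sense of induction may be opposite. Fallback: starting from 23, closure with NaOAc in refluxing EtOH would give racemic 22. Resolution by preparative chromatography on an amylose tris(3,5-dimethylphenylcarbamate) phase would give 24, where the route is rejoined. The unwanted (2R)-5,7-bis(benzyloxy)-2-(4-{[5,7-bis(benzyloxy)-2-(4-benzyloxyphenyl)-4-oxo-4H-chromen-3-yl]oxy}phenyl)chroman-4-one F1 would be reopened with KOH to 23 and recycled.

- **Step 5.** Displacement by the hindered, delocalised flavonolate may be slow, and decomposition of the flavonolate or the aldehyde at high temperature may compete. Fallback: starting from 8, an Ullmann-type coupling with ethyl (E)-4-bromocinnamate (CuI, N,N-dimethylglycine, Cs2CO3, dioxane, 100 °C) would give ethyl (E)-3-(4-{[5,7-bis(benzyloxy)-2-(4-benzyloxyphenyl)-4-oxo-4H-chromen-3-yl]oxy}phenyl)acrylate F2. Saponification (LiOH, THF/H2O, rt) would return to the route at 13, bypassing 10 and step 6.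

- **Step 12.** Over-reduction may occur, either by hydrogenolysis of the benzylic C2–O1 bond or by reduction of a C4 ketone. Debenzylation may stall as partly deprotected material precipitates. Fallback: starting from 24, Lewis-acid cleavage with BCl3 and pentamethylbenzene as cation scavenger (CH2Cl2, −78 °C) would give 25 directly; the low temperature is meant to limit ionisation at C2. This fallback makes no compound outside the list (F0).

- **Step 8.** Benzylic deprotonation of a benzyl ether with Wittig rearrangement, or anionic Fries migration of the carbamate, may compete with ortho-lithiation. Fallback: starting from 14, bromination ortho to the hydroxyl (NBS, CH2Cl2, −78 °C, separation from the para isomer) would give 2-bromo-3,5-bis(benzyloxy)phenol F3. Silylation (HMDS, THF, reflux) would give [2-bromo-3,5-bis(benzyloxy)phenoxy]trimethylsilane F4. Bromine–lithium exchange with n-BuLi at −100 °C would trigger a retro-Brook shift of silicon from oxygen to carbon to give the lithium salt of 19, and Tf2O would give 20, where the route is rejoined.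

## Further compounds

F0 | step 10 | none | none
F1 | step 11 | (2R)-5,7-bis(benzyloxy)-2-(4-{[5,7-bis(benzyloxy)-2-(4-benzyloxyphenyl)-4-oxo-4H-chromen-3-yl]oxy}phenyl)chroman-4-one | O=C1C[C@H](c2ccc(Oc3c(-c4ccc(OCc5ccccc5)cc4)oc4cc(OCc5ccccc5)cc(OCc5ccccc5)c4c3=O)cc2)Oc2cc(OCc3ccccc3)cc(OCc3ccccc3)c21
F2 | step 5 | ethyl (E)-3-(4-{[5,7-bis(benzyloxy)-2-(4-benzyloxyphenyl)-4-oxo-4H-chromen-3-yl]oxy}phenyl)acrylate | CCOC(=O)/C=C/c1ccc(Oc2c(-c3ccc(OCc4ccccc4)cc3)oc3cc(OCc4ccccc4)cc(OCc4ccccc4)c3c2=O)cc1
F0 | step 12 | none | none
F3 | step 8 | 2-bromo-3,5-bis(benzyloxy)phenol | Oc1cc(OCc2ccccc2)cc(OCc2ccccc2)c1Br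
F4 | step 8 | [2-bromo-3,5-bis(benzyloxy)phenoxy]trimethylsilane | C[Si](C)(C)Oc1cc(OCc2ccccc2)cc(OCc2ccccc2)c1Br
A1 | alternative 1 | 1-[4-(benzyloxy)phenyl]-2-(4-bromophenoxy)ethan-1-one | O=C(COc1ccc(Br)cc1)c1ccc(OCc2ccccc2)cc1
A2 | alternative 1 | 2,4,6-trifluorobenzoyl chloride | O=C(Cl)c1c(F)cc(F)cc1F
A3 | alternative 1 | 2-(4-benzyloxyphenyl)-3-(4-bromophenoxy)-5,7-difluoro-4H-chromen-4-one | O=c1c(Oc2ccc(Br)cc2)c(-c2ccc(OCc3ccccc3)cc2)oc2cc(F)cc(F)c12
A4 | alternative 2 | methyl (9R)-9-[(tert-butyldimethylsilyl)oxy]-9-(4-{[5,7-bis(benzyloxy)-2-(4-benzyloxyphenyl)-4-oxo-4H-chromen-3-yl]oxy}phenyl)-3,5,7-trioxononanoate | COC(=O)CC(=O)CC(=O)CC(=O)C[C@H](c1ccc(Oc2c(-c3ccc(OCc4ccccc4)cc3)oc3cc(OCc4ccccc4)cc(OCc4ccccc4)c3c2=O)cc1)O[Si](C)(C)C(C)(C)C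
A5 | alternative 2 | (3R)-3-[(tert-butyldimethylsilyl)oxy]-3-(4-{[5,7-bis(benzyloxy)-2-(4-benzyloxyphenyl)-4-oxo-4H-chromen-3-yl]oxy}phenyl)-1-(2,4,6-trihydroxyphenyl)propan-1-one | O=C(C[C@H](c1ccc(Oc2c(-c3ccc(OCc4ccccc4)cc3)oc3cc(OCc4ccccc4)cc(OCc4ccccc4)c3c2=O)cc1)O[Si](C)(C)C(C)(C)C)c1c(O)cc(O)cc1O
A6 | alternative 3 | 1-[2,4-bis(benzyloxy)-6-hydroxyphenyl]-2-[4-(1,3-dioxolan-2-yl)phenoxy]ethan-1-one | O=C(COc1ccc(C2OCCO2)cc1)c1c(O)cc(OCc2ccccc2)cc1OCc1ccccc1
A7 | alternative 3 | 4-(benzyloxy)benzoyl chloride | O=C(Cl)c1ccc(OCc2ccccc2)cc1
A8 | alternative 3 | 5,7-bis(benzyloxy)-2-(4-benzyloxyphenyl)-3-[4-(1,3-dioxolan-2-yl)phenoxy]-4H-chromen-4-one | O=c1c(Oc2ccc(C3OCCO3)cc2)c(-c2ccc(OCc3ccccc3)cc2)oc2cc(OCc3ccccc3)cc(OCc3ccccc3)c12
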